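**Strategy.** Everything rests on disconnecting the C3a–C3 bond of the dihydrofuran ring (ring B). The precursor is an acyclic ether: an ortho-iodo, para-bromo guaiacol O-linked to (S)-1-(3,4-dimethoxyphenyl)allyl, whose carbinol carbon is the future C2 and whose vinyl group is the future C3 with its methyl. A 5-exo-trig aryl radical cyclisation forms C3a–C3, closes ring B, turns the terminal CH2 into the C3 methyl and sets C3 trans to the C2 aryl group. It exploits that C3 carries only CH3 and H beside its ring bonds and that C3a lies ortho to O1 on ring A. The surviving bromine at C5 then takes up the erythro-diol chain from (S)-lactate.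

Key step: step 4

Conventions and assumptions:
- Benzofuran numbering is used (O1, C2, C3, C3a, C4–C7, C7a). Ring A is the benzene ring of the benzofuran, ring B the dihydrofuran ring, ring C the 3,4-dimethoxyphenyl group.
- The target is (2S,3S) in ring B (trans) and (1R,2S) in the side chain (erythro diol).
- Compounds 1, 3 and 8 are taken as purchasable.
- L is the phosphoramidite from (S)-1,1'-bi-2-naphthol and bis[(S)-1-phenylethyl]amine, written (Sa,Sc,Sc)-L. It is assumed to steer the phenoxide to the allyl face that gives the (S)-ether; if a first run shows the opposite sense, the antipodal ligand is used and nothing else changes.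

Step 1
Reactants: 1 4-bromo-2-methoxyphenol
Product: 2 4-bromo-2-iodo-6-methoxyphenol
Conditions: NIS, TsOH·H2O (10 mol%), MeCN, 0 °C to rt
Reagents that add atoms: N-iodosuccinimide, O=C1CCC(=O)N1I
Why: Electrophilic aromatic iodination, in which the free hydroxyl group directs to its only open ortho position because the para position is blocked by bromine.

Step 2
Reactants: 3 (E)-3-(3,4-dimethoxyphenyl)prop-2-en-1-ol
Product: 4 (E)-3-(3,4-dimethoxyphenyl)prop-2-en-1-yl methyl carbonate
Conditions: ClCO2Me, pyridine, CH2Cl2, 0 °C
Reagents that add atoms: methyl chloroformate, COC(=O)Cl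
Why: O-acylation of the primary allylic alcohol with a chloroformate should give the linear carbonate that serves as the ionisable allyl donor, with the E-alkene untouched.

Step 3
Reactants: 2 4-bromo-2-iodo-6-methoxyphenol; 4 (E)-3-(3,4-dimethoxyphenyl)prop-2-en-1-yl methyl carbonate
Product: 6 5-bromo-2-{[(1S)-1-(3,4-dimethoxyphenyl)prop-2-en-1-yl]oxy}-1-iodo-3-methoxybenzene, via sodium phenoxide 5 (not isolated)
Conditions: NaH, THF, 0 °C; then 4, [Ir(cod)Cl]2 (2 mol%, cod = 1,5-cyclooctadiene), (Sa,Sc,Sc)-L (4 mol%), catalyst pre-activated with n-PrNH2, THF, rt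
Reagents that add atoms: none
Why: Iridium-catalysed asymmetric allylic etherification (a Tsuji–Trost-type substitution), in which the cyclometalated iridium–phosphoramidite catalyst ionises the carbonate and the phenoxide attacks the aryl-substituted allyl terminus to give the branched ether, the stereocentre (the future C2) being set by the chiral ligand.

Step 4
Reactants: 6 5-bromo-2-{[(1S)-1-(3,4-dimethoxyphenyl)prop-2-en-1-yl]oxy}-1-iodo-3-methoxybenzene
Product: 7 (2S,3S)-5-bromo-2-(3,4-dimethoxyphenyl)-7-methoxy-3-methyl-2,3-dihydro-1-benzofuran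
Conditions: Bu3SnH (1.15 equiv, about 0.1 M), Et3B (0.2 equiv)/air, PhMe, 0 °C to rt
Reagents that add atoms: none
Why: Bu3Sn• (chain started by Et3B/air) abstracts iodine from C3a much faster than bromine from C5, the σ-aryl radical adds to the inner vinyl carbon, and the primary radical so formed takes hydrogen from Bu3SnH, so that the terminal CH2 becomes the C3 methyl group. The closest known reaction type is the tin hydride aryl radical cyclisation of ortho-haloaryl allyl ethers to 3-methyl-2,3-dihydrobenzofurans. Ring B, the only ring formed, closes in the 5-exo-trig mode, which for this radical is far faster than 6-endo closure or hydrogen transfer to the uncyclised aryl radical. The new stereocentre C3 is controlled by the existing C2 centre (1,2-induction, substrate control): in the transition state the terminal CH2 sits on the side of the small C2 hydrogen, away from ring C (allylic strain), which places the methyl group trans to the aryl group, that is (2S,3S). The step needs iodine-over-bromine selectivity, secured by the weaker C–I bond and only a small excess of stannane, and fast quenching of the primary radical before it can reopen to the stabilised α-aryloxybenzyl radical, secured by the stannane concentration of about 0.1 M.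

Step 5
Reactants: 8 ethyl (S)-lactate
Product: 9 (S)-2-hydroxy-N-methoxy-N-methylpropanamide
Conditions: MeNH(OMe)·HCl, i-PrMgCl, THF, −20 to 0 °C
Reagents that add atoms: N,O-dimethylhydroxylamine hydrochloride, CNOC.Cl
Why: Aminolysis of the ester by the chloromagnesium amide of N,O-dimethylhydroxylamine should give the N-methoxy-N-methylamide without touching the α-stereocentre, which is shielded from enolisation as its alkoxide.

Step 6
Reactants: 7 (2S,3S)-5-bromo-2-(3,4-dimethoxyphenyl)-7-methoxy-3-methyl-2,3-dihydro-1-benzofuran; 9 (S)-2-hydroxy-N-methoxy-N-methylpropanamide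
Product: 13 (2S)-1-[(2S,3S)-2-(3,4-dimethoxyphenyl)-7-methoxy-3-methyl-2,3-dihydro-1-benzofuran-5-yl]-2-hydroxypropan-1-one, via aryllithium 10 (not isolated), via chloromagnesium alkoxide 11 (not isolated), via tetrahedral adduct 12 (not isolated)
Conditions: 7, n-BuLi, THF, −78 °C; separately 9, i-PrMgCl, THF, −20 °C (1.3 equiv of 11); combine, −78 to 0 °C; cold 0.5 M aq HCl
Reagents that add atoms: none
Why: Bromine–lithium exchange followed by acyl substitution on an N-methoxy-N-methylamide, in which the chelated tetrahedral adduct stops the addition at the ketone stage and the pre-formed α-alkoxide prevents both quenching of the aryllithium and enolisation, so the lactate stereocentre should be carried through unchanged.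

Step 7
Reactants: 13 (2S)-1-[(2S,3S)-2-(3,4-dimethoxyphenyl)-7-methoxy-3-methyl-2,3-dihydro-1-benzofuran-5-yl]-2-hydroxypropan-1-one
Product: 14 (1R,2S)-1-[(2S,3S)-2-(3,4-dimethoxyphenyl)-7-methoxy-3-methyl-2,3-dihydro-1-benzofuran-5-yl]propane-1,2-diol
Conditions: Zn(BH4)2, Et2O, −20 to 0 °C; then water
Reagents that add atoms: none
Why: Chelation-controlled hydride reduction of an α-hydroxy ketone, in which zinc ties the carbonyl and hydroxyl oxygens into a five-membered chelate and hydride enters from the side of the small α-hydrogen, which should give the anti (erythro) diol, that is (1R) next to (2S).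

**Compound list**

1 | 4-bromo-2-methoxyphenol | COc1cc(Br)ccc1O | starting material
2 | 4-bromo-2-iodo-6-methoxyphenol | COc1cc(Br)cc(I)c1O | intermediate
3 | (E)-3-(3,4-dimethoxyphenyl)prop-2-en-1-ol | COc1ccc(/C=C/CO)cc1OC | starting material
4 | (E)-3-(3,4-dimethoxyphenyl)prop-2-en-1-yl methyl carbonate | COC(=O)OC/C=C/c1ccc(OC)c(OC)c1 | intermediate
5 | sodium 4-bromo-2-iodo-6-methoxyphenoxide | COc1cc(Br)cc(I)c1[O-].[Na+] | intermediate
6 | 5-bromo-2-{[(1S)-1-(3,4-dimethoxyphenyl)prop-2-en-1-yl]oxy}-1-iodo-3-methoxybenzene | C=C[C@H](Oc1c(I)cc(Br)cc1OC)c1ccc(OC)c(OC)c1 | intermediate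
7 | (2S,3S)-5-bromo-2-(3,4-dimethoxyphenyl)-7-methoxy-3-methyl-2,3-dihydro-1-benzofuran | COc1ccc([C@H]2Oc3c(OC)cc(Br)cc3[C@@H]2C)cc1OC | intermediate
8 | ethyl (S)-lactate | CCOC(=O)[C@H](C)O | starting material
9 | (S)-2-hydroxy-N-methoxy-N-methylpropanamide | C[C@H](O)C(=O)N(C)OC | intermediate
10 | [(2S,3S)-2-(3,4-dimethoxyphenyl)-7-methoxy-3-methyl-2,3-dihydro-1-benzofuran-5-yl]lithium | COc1ccc([C@H]2Oc3c(OC)cc([Li])cc3[C@@H]2C)cc1OC | intermediate
11 | chloromagnesium alkoxide of amide 9 | C[C@H](O[Mg]Cl)C(=O)N(C)OC | intermediate
12 | tetrahedral adduct of 10 and 11 (lithium and chloromagnesium alkoxide, hemiaminal carbon undefined) | COc1ccc([C@H]2Oc3c(OC)cc(C(O[Li])(N(C)OC)[C@H](C)O[Mg]Cl)cc3[C@@H]2C)cc1OC | intermediate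
13 | (2S)-1-[(2S,3S)-2-(3,4-dimethoxyphenyl)-7-methoxy-3-methyl-2,3-dihydro-1-benzofuran-5-yl]-2-hydroxypropan-1-one | COc1ccc([C@H]2Oc3c(OC)cc(C(=O)[C@H](C)O)cc3[C@@H]2C)cc1OC | intermediate
14 | (1R,2S)-1-[(2S,3S)-2-(3,4-dimethoxyphenyl)-7-methoxy-3-methyl-2,3-dihydro-1-benzofuran-5-yl]propane-1,2-diol | COc1ccc([C@H]2Oc3c(OC)cc([C@@H](O)[C@H](C)O)cc3[C@@H]2C)cc1OC | target

**Step count.** Total: 7 steps. Longest linear sequence: 5 steps (step 1 or 2, then steps 3, 4, 6 and 7).

**Steps most likely to fail**

1. Step 3. The attack of the doubly ortho-substituted phenoxide on the allyl–iridium intermediate may be slow. The product is an electron-rich 1-arylallyl ether with a good aryloxide leaving group, so it may re-ionise on the catalyst, isomerise to the linear ether and lose enantiomeric purity. The fallback sets out from carbonate 4 and phenol 2 and comes back to the route at ether 6. The oxygen nucleophile is changed to a small one whose product cannot re-ionise. Carbonate 4 with KOSiEt3 and the same [Ir(cod)Cl]2/phosphoramidite system, but with the antipodal (Ra,Rc,Rc) ligand (CH2Cl2, rt), should give (R)-{[1-(3,4-dimethoxyphenyl)prop-2-en-1-yl]oxy}triethylsilane F1. Bu4NF in THF should free (R)-1-(3,4-dimethoxyphenyl)prop-2-en-1-ol F2. A Mitsunobu reaction of F2 with phenol 2 (PPh3, DIAD, toluene, −20 °C) should then give 6 with inversion at the carbinol carbon. The acidic phenol, the low temperature and the non-polar solvent favour the SN2 path over ionisation.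

2. Step 4. The facial selectivity of the radical addition to the vinyl group may be only moderate. The cyclised primary radical may also reopen by β-scission to the α-aryloxybenzyl radical before it is reduced, which would erode the configuration at C2 or lead to ring enlargement, and over-reduction would remove the bromine. The fallback sets out from phenol 2 and comes back to the route at bromide 7. It gives up the radical closure, builds C3 first and closes ring B at O1–C2 under thermodynamic control.
   - Phenol 2 is protected (MOMCl, i-Pr2NEt, CH2Cl2) as 5-bromo-1-iodo-3-methoxy-2-(methoxymethoxy)benzene F3.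
   - Iodine–magnesium exchange (i-PrMgCl, THF, −20 °C) and transmetalation with ZnI2 should give [5-bromo-3-methoxy-2-(methoxymethoxy)phenyl]zinc iodide F4.
   - A stereoconvergent Negishi arylation of purchased racemic 2-bromo-1-(3,4-dimethoxyphenyl)propan-1-one with F4 (NiCl2·glyme, chiral bis(oxazolinyl)pyridine ligand, glyme/THF, −30 °C) should give (S)-2-[5-bromo-3-methoxy-2-(methoxymethoxy)phenyl]-1-(3,4-dimethoxyphenyl)propan-1-one F5. The ligand enantiomer is chosen to give the (S)-ketone.
   - NaBH4 (MeOH, 0 °C) should give (2S)-2-[5-bromo-3-methoxy-2-(methoxymethoxy)phenyl]-1-(3,4-dimethoxyphenyl)propan-1-ol F6 as a mixture of carbinol epimers, which does not matter.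
   - TsOH in MeOH/CH2Cl2 should remove the methoxymethyl group and ionise the electron-rich benzylic carbinol. The phenol oxygen then closes to the more stable trans-dihydrobenzofuran 7, with C3 untouched.

3. Step 6. Proton transfer between the aryllithium and the amide (incomplete alkoxide formation or α-deprotonation), or sluggish addition to the alkoxide-bearing amide, would return debrominated material. The free α-hydroxy ketone may also racemise or rearrange during work-up. The fallback sets out from amide 9 and bromide 7 and comes back to the route at ketone 13, with the hydroxyl group masked. Amide 9 with TBSCl and imidazole (DMF) should give (S)-2-[(tert-butyldimethylsilyl)oxy]-N-methoxy-N-methylpropanamide F7. Aryllithium 10 (from 7, n-BuLi, THF, −78 °C) should add to F7 to give (2S)-2-[(tert-butyldimethylsilyl)oxy]-1-[(2S,3S)-2-(3,4-dimethoxyphenyl)-7-methoxy-3-methyl-2,3-dihydro-1-benzofuran-5-yl]propan-1-one F8. HF·pyridine (THF, 0 °C) should remove the silyl group without base to give 13.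

**Further compounds**

F1 | step 3 | (R)-{[1-(3,4-dimethoxyphenyl)prop-2-en-1-yl]oxy}triethylsilane | C=C[C@@H](O[Si](CC)(CC)CC)c1ccc(OC)c(OC)c1
F2 | step 3 | (R)-1-(3,4-dimethoxyphenyl)prop-2-en-1-ol | C=C[C@@H](O)c1ccc(OC)c(OC)c1
F3 | step 4 | 5-bromo-1-iodo-3-methoxy-2-(methoxymethoxy)benzene | COCOc1c(I)cc(Br)cc1OC
F4 | step 4 | [5-bromo-3-methoxy-2-(methoxymethoxy)phenyl]zinc iodide | COCOc1c([Zn]I)cc(Br)cc1OC
F5 | step 4 | (S)-2-[5-bromo-3-methoxy-2-(methoxymethoxy)phenyl]-1-(3,4-dimethoxyphenyl)propan-1-one | COc1ccc(C(=O)[C@@H](C)c2cc(Br)cc(OC)c2OCOC)cc1OC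
F6 | step 4 | (2S)-2-[5-bromo-3-methoxy-2-(methoxymethoxy)phenyl]-1-(3,4-dimethoxyphenyl)propan-1-ol (both carbinol epimers) | COc1ccc(C(O)[C@@H](C)c2cc(Br)cc(OC)c2OCOC)cc1OC
F7 | step 6 | (S)-2-[(tert-butyldimethylsilyl)oxy]-N-methoxy-N-methylpropanamide | C[C@H](O[Si](C)(C)C(C)(C)C)C(=O)N(C)OC
F8 | step 6 | (2S)-2-[(tert-butyldimethylsilyl)oxy]-1-[(2S,3S)-2-(3,4-dimethoxyphenyl)-7-methoxy-3-methyl-2,3-dihydro-1-benzofuran-5-yl]propan-1-one | COc1ccc([C@H]2Oc3c(OC)cc(C(=O)[C@H](C)O[Si](C)(C)C(C)(C)C)cc3[C@@H]2C)cc1OC
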